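**Assumption:** the target has no stereocentre and no stereogenic double bond, so "the single enantiomer given" is taken as the one achiral compound drawn and no stereocontrol is needed.

## Retrosynthetic overview

1. Cut the C2–O(aryl) bond last: hydroquinone plus a 2-(methylsulfanyl)chromone, joined by a Cu(I)-driven thioether-to-aryl-ether exchange (the key step).
2. Trace the 8-prenyl/5-OH pattern back to a 5-O-prenyl ether through a para-Claisen–Cope shift; the prenyl ether serves as both protecting group and prenyl source and fixes 8- over 6-substitution.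
3. Open the 2-(methylsulfanyl)chromone to an o-hydroxyacetophenone, CS2 and MeI.
4. Make the mono-prenyl ether from the symmetric 2,6-dihydroxy-4-methoxyacetophenone and prenyl bromide.
5. Ring order: both benzene rings are bought; the γ-pyranone is the only ring formed (step 2).

## Route

**Step 1**
Reactants: 1 1-(2,6-dihydroxy-4-methoxyphenyl)ethan-1-one; 2 1-bromo-3-methylbut-2-ene (prenyl bromide)
Product: 3 1-{2-hydroxy-4-methoxy-6-[(3-methylbut-2-en-1-yl)oxy]phenyl}ethan-1-one
Conditions: K2CO3 (1.2 equiv), 2 (1.05 equiv), acetone, reflux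
Reagents that add atoms: none
Why: Williamson O-alkylation of a symmetric diol, so either hydroxyl gives the same ether, and the remaining hydroxyl is locked in a hydrogen bond to the ketone and resists a second alkylation.

**Step 2**
Reactants: 3 1-{2-hydroxy-4-methoxy-6-[(3-methylbut-2-en-1-yl)oxy]phenyl}ethan-1-one
Product: 5 7-methoxy-5-[(3-methylbut-2-en-1-yl)oxy]-2-(methylsulfanyl)-4H-chromen-4-one, via ketene dithioacetal 4 (not isolated)
Conditions: t-BuOK (3.2 equiv), CS2 (1.2 equiv), THF, 0 °C to rt; then MeI (2.1 equiv), 0 to 50 °C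
Reagents that add atoms: carbon disulfide S=C=S; iodomethane CI
Why: The ketone enolate adds to CS2 and double S-methylation gives the α-oxoketene dithioacetal, whose only free phenoxide closes the pyranone by intramolecular oxa-Michael addition–elimination with loss of methanethiolate, which places the prenyloxy group at C5 without ambiguity.

**Step 3**
Reactants: 5 7-methoxy-5-[(3-methylbut-2-en-1-yl)oxy]-2-(methylsulfanyl)-4H-chromen-4-one
Product: 8 5-hydroxy-7-methoxy-8-(3-methylbut-2-en-1-yl)-2-(methylsulfanyl)-4H-chromen-4-one, via ortho-dienone 6 (not isolated), via para-dienone 7 (not isolated)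
Conditions: Eu(fod)3 (10 mol %), NaHCO3, PhCl, 85 °C
Reagents that add atoms: none
Why: Para-Claisen–Cope rearrangement, in which Eu(III) chelated between C4=O and the C5 ether oxygen speeds the [3,3] shift to C6, the crowded dienone 6 undergoes a Cope [3,3] shift to C8 faster than it enolises, and dienone 7 tautomerises to the chelated 5-phenol (the transient C6 and C8 stereocentres are racemic and vanish on aromatisation).

**Step 4**
Reactants: 8 5-hydroxy-7-methoxy-8-(3-methylbut-2-en-1-yl)-2-(methylsulfanyl)-4H-chromen-4-one; 9 benzene-1,4-diol (hydroquinone)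
Product: 10 5-hydroxy-2-(4-hydroxyphenoxy)-7-methoxy-8-(3-methylbut-2-en-1-yl)-4H-chromen-4-one (7-O-methylepimedonin G)
Conditions: Cu(I) thiophene-2-carboxylate (CuTC, 2.0 equiv), 9 (5 equiv), degassed THF, 55 °C, Ar
Reagents that add atoms: none
Why: Proposed new method: a direct, oxidant-free exchange of the C2–SMe group for an aryloxy group, in which thiophilic Cu(I) binds the sulfur of the vinylogous thioester and raises the electrophilicity of C2, the carboxylate passes the phenol on as a copper phenoxide that adds at C2 (oxa-Michael), and the O,S-acetal enolate collapses with loss of insoluble CuSMe, which makes an otherwise uphill thiolate-for-aryloxide exchange irreversible; excess hydroquinone suppresses double arylation and the chelated 5-OH is not nucleophilic; the closest known reaction types are Cu(I)/Ag(I)-promoted thioester-to-ester exchange, Cu(I)-carboxylate C–S activation in Liebeskind–Srogl coupling, and addition–elimination of phenoxides on 2-sulfinyl- or 2-sulfonylchromones.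

## Compound list

1 | 1-(2,6-dihydroxy-4-methoxyphenyl)ethan-1-one | CC(=O)c1c(O)cc(OC)cc1O | starting material
2 | 1-bromo-3-methylbut-2-ene (prenyl bromide) | CC(C)=CCBr | starting material
3 | 1-{2-hydroxy-4-methoxy-6-[(3-methylbut-2-en-1-yl)oxy]phenyl}ethan-1-one | CC(=O)c1c(O)cc(OC)cc1OCC=C(C)C | intermediate
4 | 1-{2-hydroxy-4-methoxy-6-[(3-methylbut-2-en-1-yl)oxy]phenyl}-3,3-bis(methylsulfanyl)prop-2-en-1-one (not isolated) | CSC(SC)=CC(=O)c1c(O)cc(OC)cc1OCC=C(C)C | intermediate
5 | 7-methoxy-5-[(3-methylbut-2-en-1-yl)oxy]-2-(methylsulfanyl)-4H-chromen-4-one | COc1cc(OCC=C(C)C)c2c(=O)cc(SC)oc2c1 | intermediate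
6 | 7-methoxy-6-(2-methylbut-3-en-2-yl)-2-(methylsulfanyl)-6H-chromene-4,5-dione (racemic at C6, not isolated) | COC1=CC2=C(C(=O)C=C(SC)O2)C(=O)C1C(C)(C)C=C | intermediate
7 | 7-methoxy-8-(3-methylbut-2-en-1-yl)-2-(methylsulfanyl)-8H-chromene-4,5-dione (racemic at C8, not isolated) | COC1=CC(=O)C2=C(OC(SC)=CC2=O)C1CC=C(C)C | intermediate
8 | 5-hydroxy-7-methoxy-8-(3-methylbut-2-en-1-yl)-2-(methylsulfanyl)-4H-chromen-4-one | COc1cc(O)c2c(=O)cc(SC)oc2c1CC=C(C)C | intermediate
9 | benzene-1,4-diol (hydroquinone) | Oc1ccc(O)cc1 | starting material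
10 | 5-hydroxy-2-(4-hydroxyphenoxy)-7-methoxy-8-(3-methylbut-2-en-1-yl)-4H-chromen-4-one (7-O-methylepimedonin G) | COc1cc(O)c2c(=O)cc(Oc3ccc(O)cc3)oc2c1CC=C(C)C | target

## Step count and risk

Total step count: 4.
Longest linear sequence: 4 steps (1 → 3 → 5 → 8 → 10).

**Step 4 (proposed new C–O exchange; highest risk).** Copper may fail to activate the thioether enough, or hydroquinone may be arylated twice. The fallback uses known chemistry, sets out from 8 and comes back at 10. Sulfide 8 is oxidised at sulfur with catalytic ammonium heptamolybdate and 30% H2O2 in EtOH (0 °C to rt), conditions that oxidise sulfur well before a trisubstituted alkene, to give 5-hydroxy-7-methoxy-8-(3-methylbut-2-en-1-yl)-2-(methylsulfonyl)-4H-chromen-4-one F6. F6 is then treated with hydroquinone 9 (5 equiv) and K2CO3 in DMF at rt, where the phenoxide displaces methanesulfinate by addition–elimination to give 10.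

**Step 3 (para-Claisen–Cope).** The ortho-dienone may enolise to the 6-(1,1-dimethylallyl) isomer instead of undergoing the Cope shift. The fallback drops the sigmatropic transfer in favour of direct C-alkylation and a protecting-group-controlled ring closure; it sets out from 1 and comes back at 8. Compound 1 is C-prenylated with 2 in 10% aqueous KOH (0 °C to rt; the ring is symmetric, so only one mono-C-prenyl product exists) to give 1-[2,6-dihydroxy-4-methoxy-3-(3-methylbut-2-en-1-yl)phenyl]ethan-1-one F2. The less hindered hydroxyl is protected with MOMCl and i-Pr2NEt in CH2Cl2 at 0 °C to give 1-[2-hydroxy-4-methoxy-6-(methoxymethoxy)-3-(3-methylbut-2-en-1-yl)phenyl]ethan-1-one F3. Annulation as in step 2 (t-BuOK, CS2, then MeI) passes through 1-[2-hydroxy-4-methoxy-6-(methoxymethoxy)-3-(3-methylbut-2-en-1-yl)phenyl]-3,3-bis(methylsulfanyl)prop-2-en-1-one F4, which can only close through the hydroxyl next to the prenyl group, and gives 7-methoxy-5-(methoxymethoxy)-8-(3-methylbut-2-en-1-yl)-2-(methylsulfanyl)-4H-chromen-4-one F5. The peri MOM ether is removed with 1 M HCl in MeOH at 40 °C to reach 8.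

**Step 2 (one-pot annulation).** Excess MeI may O-methylate the phenoxide, or the dithioacetal may close incompletely. The fallback closes the ring before any alkylation; it sets out from 3 and comes back at 5. Compound 3 is treated with t-BuOK and CS2 in THF and then with cold 1 M HCl, so that the β-keto dithioacid cyclises with loss of hydrogen sulfide to 4-hydroxy-7-methoxy-5-[(3-methylbut-2-en-1-yl)oxy]-2H-chromene-2-thione F1, which is isolated. F1 is then S-methylated with one equivalent of MeI and K2CO3 in acetone to give 5.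

## Further compounds

F1 | step 2 | 4-hydroxy-7-methoxy-5-[(3-methylbut-2-en-1-yl)oxy]-2H-chromene-2-thione | COc1cc(OCC=C(C)C)c2c(O)cc(=S)oc2c1
F2 | step 3 | 1-[2,6-dihydroxy-4-methoxy-3-(3-methylbut-2-en-1-yl)phenyl]ethan-1-one | CC(=O)c1c(O)cc(OC)c(CC=C(C)C)c1O
F3 | step 3 | 1-[2-hydroxy-4-methoxy-6-(methoxymethoxy)-3-(3-methylbut-2-en-1-yl)phenyl]ethan-1-one | CC(=O)c1c(OCOC)cc(OC)c(CC=C(C)C)c1O
F4 | step 3 | 1-[2-hydroxy-4-methoxy-6-(methoxymethoxy)-3-(3-methylbut-2-en-1-yl)phenyl]-3,3-bis(methylsulfanyl)prop-2-en-1-one (not isolated) | CSC(SC)=CC(=O)c1c(OCOC)cc(OC)c(CC=C(C)C)c1O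
F5 | step 3 | 7-methoxy-5-(methoxymethoxy)-8-(3-methylbut-2-en-1-yl)-2-(methylsulfanyl)-4H-chromen-4-one | COCOc1cc(OC)c(CC=C(C)C)c2oc(SC)cc(=O)c12
F6 | step 4 | 5-hydroxy-7-methoxy-8-(3-methylbut-2-en-1-yl)-2-(methylsulfonyl)-4H-chromen-4-one | COc1cc(O)c2c(=O)cc(S(C)(=O)=O)oc2c1CC=C(C)C
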